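**Retrosynthetic overview**

1. Eudesmane locants are used throughout: ring C5–C6–C7–C8–C9–C10; C5 carries C4(C15)–C3–C2–C1–OH, C6 the ester oxygen, C7 the C11(=C13)–C12 unit, C8 the lactone oxygen, C10 the methyl C14. Late disconnections: C12–O8 lactone (closed last), O6 ester, C11=C13 (Mannich/elimination), C4–H (O6-directed hydrogenation of C4=C15), C5–C4 (Suzuki–Miyaura), leading back to an all-cis 5-bromocyclohex-5(10)-en-6-ol.
2. Feature used: without C5 the carbocycle is a cyclopentene (C6=C10, methyl on C10) whose C7 and C8 carry, on one face, the C11–C12 carbonyl chain and O8, and the C12 carbonyl oxygen is 1,5 to C6. Dibromocarbene supplies C5, silver-induced opening of the C6–C10 bond widens the ring to six, and the C12 carbonyl oxygen becomes O6.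
3. A closed C12–O8 γ-lactone cannot deliver that oxygen: its carbonyl points away from C6, and bonding would require a bridgehead dioxacarbenium ion in a 2,6-dioxabicyclo[2.2.1]heptane. The carbonyl is therefore carried as the open-chain N,N-dimethylamide with O8 silylated; the dibromocyclopropane and the all-cis bromocyclohexenol are the same compounds with the C12–O8 bond still open.
4. This cyclopentene amide comes in two steps from (R)-4-(tert-butyldimethylsilyloxy)cyclopent-2-enone: methyllithium addition, then Eschenmoser–Claisen rearrangement, which turns the C10–O bond into the C7–C11 bond cis to O8.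
5. Ring order: cyclopentene (purchased) → cyclopropane (step 3) → six-membered carbocycle (step 4) → γ-lactone (step 12).

Key step: step 4

Remark: enantiopure (R)-4-(tert-butyldimethylsilyloxy)cyclopent-2-en-1-one is taken as purchasable; TBS = tert-butyldimethylsilyl, SPhos = 2-dicyclohexylphosphino-2′,6′-dimethoxybiphenyl, MeOBpin = 2-methoxy-4,4,5,5-tetramethyl-1,3,2-dioxaborolane.

**Route**

Step 1
Reactants: 1 (R)-4-(tert-butyldimethylsilyloxy)cyclopent-2-en-1-one
Product: 2 (1S,4R)-4-(tert-butyldimethylsilyloxy)-1-methylcyclopent-2-en-1-ol (hydroxyl cis to silyloxy)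
Conditions: MeLi, Et2O, −78 °C; then H2O
Reagents that add atoms: methyllithium, [Li]C
Why: 1,2-addition of the hard organolithium to the enone carbonyl should occur on the face opposite the C8 silyloxy group, so the tertiary C10 hydroxyl ends up cis to O8 (any trans isomer is removed by chromatography).

Step 2
Reactants: 2 (1S,4R)-4-(tert-butyldimethylsilyloxy)-1-methylcyclopent-2-en-1-ol
Product: 4 2-[(1S,5R)-5-(tert-butyldimethylsilyloxy)-3-methylcyclopent-2-en-1-yl]-N,N-dimethylacetamide (side chain cis to silyloxy), via ketene N,O-acetal 3 (not isolated)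
Conditions: MeC(OMe)2NMe2, xylene, 140 °C, MeOH distilled off
Reagents that add atoms: N,N-dimethylacetamide dimethyl acetal, CC(OC)(OC)N(C)C
Why: Eschenmoser–Claisen rearrangement: alcohol exchange gives the ketene N,O-acetal, whose suprafacial [3,3] shift replaces the C10–O bond by a C7–C11 bond on the same face, which sets C7 cis to O8 and leaves the trisubstituted alkene at C6=C10.

Step 3
Reactants: 4 2-[(1S,5R)-5-(tert-butyldimethylsilyloxy)-3-methylcyclopent-2-en-1-yl]-N,N-dimethylacetamide; 5 bromoform
Product: 6 2-[(1S,2S,3R,5R)-6,6-dibromo-3-(tert-butyldimethylsilyloxy)-5-methylbicyclo[3.1.0]hexan-2-yl]-N,N-dimethylacetamide (CBr2 bridge trans to side chain and silyloxy)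
Conditions: KOtBu, toluene–hexane, −20 → 0 °C; used crude and cold
Reagents that add atoms: none
Why: Cheletropic [2+1] addition of dibromocarbene (α-elimination from bromoform) to the electron-rich trisubstituted alkene should occur on the face away from the C7 chain and the C8 silyl ether; the two new centres C6 and C10 are erased in step 4.

Step 4
Reactants: 6 2-[(1S,2S,3R,5R)-6,6-dibromo-3-(tert-butyldimethylsilyloxy)-5-methylbicyclo[3.1.0]hexan-2-yl]-N,N-dimethylacetamide
Product: 8 2-[(1S,2R,6R)-3-bromo-6-(tert-butyldimethylsilyloxy)-2-hydroxy-4-methylcyclohex-3-en-1-yl]-N,N-dimethylacetamide (O6 and C11 and O8 all cis), via iminium ether tetrafluoroborate 7 (not isolated)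
Conditions: AgBF4 (1.5 equiv), CH2Cl2, 4 Å MS, −40 → 0 °C, dark; then 1 M aq KOH, THF, 0 °C
Reagents that add atoms: potassium hydroxide, [K+].[OH-]
Why: Proposed new method: monovalent silver pulls off the bromide lying over the five-membered ring while the C6–C10 bond opens in the disrotatory sense fixed by orbital symmetry for ionising cyclopropyl halides, so the six-membered carbocycle arises by ring expansion (2π-electrocyclic opening, not a cyclisation) as a C6–C5–C10 allyl cation with the second bromide left on C5. The carbonyl oxygen of the freely rotating C11–C12 amide, 1,5 to C6, then closes a transient five-membered ring on C6 in a 5-exo-trig mode to give iminium ether 7, and hydroxide adds to C12 so that the anionic hemi-orthoamide, unable to expel an amide anion, loses the C6 alkoxide (the base-side partition known for imidate salts) and leaves the former carbonyl oxygen as the free O6 hydroxyl. The closest known reactions are the silver-assisted ring expansion of gem-dibromobicyclo[3.1.0]hexanes to 2-bromocyclohex-2-enyl derivatives with external or tethered oxygen and nitrogen traps, and the halocyclisation of unsaturated tertiary amides through iminium ethers; capture of this cation by an amide carbonyl is untested. The only new stereocentre, C6, is set by C7, because the three-atom tether can close only a cis-fused five-membered ring, which places O6 on the face of C11 and O8. The step needs attack at C6 instead of C10 and capture ahead of proton loss to a bromodiene: C10 is out of reach of the tether and no base or second nucleophile is present until the hydroxide quench, so the tetrasubstituted C5=C10 bromoalkene should result.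

Step 5
Reactants: 9 pent-4-yn-1-ol
Product: 10 tert-butyldimethyl(pent-4-yn-1-yloxy)silane
Conditions: TBSCl, imidazole, CH2Cl2, 0 °C → rt
Reagents that add atoms: tert-butyldimethylsilyl chloride, C[Si](C)(Cl)C(C)(C)C
Why: Routine silylation of the primary alcohol protects O1 through the organometallic and base steps; no stereocentre is involved.

Step 6
Reactants: 10 tert-butyldimethyl(pent-4-yn-1-yloxy)silane
Product: 12 2-[5-(tert-butyldimethylsilyloxy)pent-1-en-2-yl]-4,4,5,5-tetramethyl-1,3,2-dioxaborolane, via alkenylalane 11 (not isolated)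
Conditions: iBu2AlH, NiCl2(dppp) (3 mol %), THF, 0 → 22 °C; then MeOBpin, 0 → 22 °C
Reagents that add atoms: 2-methoxy-4,4,5,5-tetramethyl-1,3,2-dioxaborolane, COB1OC(C)(C)C(C)(C)O1
Why: Nickel-catalysed α-selective hydroalumination of the terminal alkyne places aluminium on the internal carbon with the dppp ligand, and aluminium-to-boron exchange then gives the 1,1-disubstituted alkenyl boronate.

Step 7
Reactants: 8 2-[(1S,2R,6R)-3-bromo-6-(tert-butyldimethylsilyloxy)-2-hydroxy-4-methylcyclohex-3-en-1-yl]-N,N-dimethylacetamide; 12 2-[5-(tert-butyldimethylsilyloxy)pent-1-en-2-yl]-4,4,5,5-tetramethyl-1,3,2-dioxaborolane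
Product: 13 2-[6-(tert-butyldimethylsilyloxy)-3-[5-(tert-butyldimethylsilyloxy)pent-1-en-2-yl]-2-hydroxy-4-methylcyclohex-3-en-1-yl]-N,N-dimethylacetamide (ring configuration of 8)
Conditions: Pd(OAc)2 (5 mol %), SPhos (10 mol %), K3PO4, toluene–H2O (degassed), 80 °C
Reagents that add atoms: none
Why: Suzuki–Miyaura coupling (oxidative addition of zerovalent palladium into C5–Br, transmetalation, reductive elimination) forms the C5–C4 bond; the bulky electron-rich biaryl phosphine is chosen for the tetrasubstituted bromide, and hydroxyl, amide and silyl ethers are tolerated.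

Step 8
Reactants: 13 2-[6-(tert-butyldimethylsilyloxy)-3-[5-(tert-butyldimethylsilyloxy)pent-1-en-2-yl]-2-hydroxy-4-methylcyclohex-3-en-1-yl]-N,N-dimethylacetamide
Product: 14 2-[6-(tert-butyldimethylsilyloxy)-3-[(2S)-5-(tert-butyldimethylsilyloxy)pentan-2-yl]-2-hydroxy-4-methylcyclohex-3-en-1-yl]-N,N-dimethylacetamide (ring configuration of 8)
Conditions: [Ir(cod)(PCy3)(py)]PF6 (5 mol %), H2 (1 atm), CH2Cl2, 0 °C → rt, stopped at one equivalent of H2
Reagents that add atoms: none
Why: Hydroxyl-directed hydrogenation: iridium held by the O6 hydroxyl (the C12 amide lies on the same face) should bind the twisted 1,1-disubstituted C4=C15 alkene in the rotamer that turns its CH2 toward the metal and add hydrogen to the alkene face turned toward C6, which should give (4S), while the hindered tetrasubstituted C5=C10 alkene reacts much more slowly.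

Step 9
Reactants: 14 2-[6-(tert-butyldimethylsilyloxy)-3-[(2S)-5-(tert-butyldimethylsilyloxy)pentan-2-yl]-2-hydroxy-4-methylcyclohex-3-en-1-yl]-N,N-dimethylacetamide
Product: 15 3-(dimethylamino)-N,N-dimethyl-2-[6-(tert-butyldimethylsilyloxy)-3-[(2S)-5-(tert-butyldimethylsilyloxy)pentan-2-yl]-2-hydroxy-4-methylcyclohex-3-en-1-yl]propanamide (C11 epimers)
Conditions: LiN(iPr)2 (2.5 equiv), THF, −78 → −40 °C; CH2=NMe2+ I−, −78 °C → rt; H2O
Reagents that add atoms: dimethyl(methylidene)ammonium iodide, C=[N+](C)C.[I-]
Why: Mannich reaction of the amide enolate (formed as the dianion with the O6 alkoxide) with the preformed iminium salt attaches C13 to C11; the C11 configuration is of no consequence, and the lithium counter-ion at low temperature should keep the O8 silyl group from migrating to O6.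

Step 10
Reactants: 15 3-(dimethylamino)-N,N-dimethyl-2-[6-(tert-butyldimethylsilyloxy)-3-[(2S)-5-(tert-butyldimethylsilyloxy)pentan-2-yl]-2-hydroxy-4-methylcyclohex-3-en-1-yl]propanamide
Product: 17 N,N-dimethyl-2-[6-(tert-butyldimethylsilyloxy)-3-[(2S)-5-(tert-butyldimethylsilyloxy)pentan-2-yl]-2-hydroxy-4-methylcyclohex-3-en-1-yl]prop-2-enamide, via trimethylammonium iodide 16 (not isolated)
Conditions: MeI, CH2Cl2, rt; evaporate; DBU, THF, rt → 40 °C
Reagents that add atoms: none
Why: N-methylation of the tertiary amine and base-induced β-elimination of trimethylamine (Hofmann-type, E1cB) should give the C11=C13 methylene group.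

Step 11
Reactants: 17 N,N-dimethyl-2-[6-(tert-butyldimethylsilyloxy)-3-[(2S)-5-(tert-butyldimethylsilyloxy)pentan-2-yl]-2-hydroxy-4-methylcyclohex-3-en-1-yl]prop-2-enamide; 18 (R)-2-methylbutanoic acid
Product: 19 O6-[(2R)-2-methylbutanoyl] ester of 17
Conditions: DCC, DMAP (0.2 equiv), CH2Cl2, 0 °C → rt
Reagents that add atoms: none
Why: Steglich esterification of the only free hydroxyl (allylic O6) with catalytic DMAP at low temperature, which limits epimerisation of the α-centre of the acid; that centre is carried over unchanged.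

Step 12
Reactants: 19 O6-[(2R)-2-methylbutanoyl] ester of 17
Product: 21 (3aR,4R,7aR)-5-[(2S)-5-hydroxypentan-2-yl]-6-methyl-3-methylidene-2-oxo-2,3,3a,4,7,7a-hexahydro-1-benzofuran-4-yl (2R)-2-methylbutanoate (CNP0291605.3), via dihydroxy amide 20 (not isolated)
Conditions: 48% aq HF, MeCN, 0 °C → rt; then TsOH·H2O (1.2 equiv), rt → 40 °C; acidic aqueous work-up
Reagents that add atoms: none
Why: Acidic fluoride removes both silyl ethers, and the freed cis γ-hydroxyl O8 attacks the C12 acrylamide carbonyl under acid catalysis (intramolecular alcoholysis of a γ-hydroxy amide), closing the cis-fused γ-lactone; O6 is blocked as the ester so only the 12,8-lactone can form, and the amine leaves as its ammonium salt and cannot add to the α-methylene lactone.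

**Compound list**

1 | (R)-4-(tert-butyldimethylsilyloxy)cyclopent-2-en-1-one | O=C1C=C[C@H](O[Si](C)(C)C(C)(C)C)C1 | starting material
2 | (1S,4R)-4-(tert-butyldimethylsilyloxy)-1-methylcyclopent-2-en-1-ol | C[C@@]1(O)C=C[C@H](O[Si](C)(C)C(C)(C)C)C1 | intermediate
3 | 1-(dimethylamino)ethenyl ether of 2 (ketene N,O-acetal) | C[C@@]1(OC(=C)N(C)C)C=C[C@H](O[Si](C)(C)C(C)(C)C)C1 | intermediate
4 | 2-[(1S,5R)-5-(tert-butyldimethylsilyloxy)-3-methylcyclopent-2-en-1-yl]-N,N-dimethylacetamide | CN(C)C(=O)C[C@H]1C=C(C)C[C@H]1O[Si](C)(C)C(C)(C)C | intermediate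
5 | bromoform | BrC(Br)Br | starting material
6 | 2-[(1S,2S,3R,5R)-6,6-dibromo-3-(tert-butyldimethylsilyloxy)-5-methylbicyclo[3.1.0]hexan-2-yl]-N,N-dimethylacetamide | CN(C)C(=O)C[C@H]1[C@@H]2C(Br)(Br)[C@]2(C)C[C@H]1O[Si](C)(C)C(C)(C)C | intermediate
7 | cis-fused bicyclic iminium ether tetrafluoroborate (O6–C12(=NMe2+)–C11 ring on the bromocyclohexene) | C[N+](C)=C1C[C@H]2[C@@H](O1)C(Br)=C(C)C[C@H]2O[Si](C)(C)C(C)(C)C.F[B-](F)(F)F | intermediate
8 | 2-[(1S,2R,6R)-3-bromo-6-(tert-butyldimethylsilyloxy)-2-hydroxy-4-methylcyclohex-3-en-1-yl]-N,N-dimethylacetamide | CN(C)C(=O)C[C@H]1[C@@H](O)C(Br)=C(C)C[C@H]1O[Si](C)(C)C(C)(C)C | intermediate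
9 | pent-4-yn-1-ol | C#CCCCO | starting material
10 | tert-butyldimethyl(pent-4-yn-1-yloxy)silane | C#CCCCO[Si](C)(C)C(C)(C)C | intermediate
11 | diisobutyl[5-(tert-butyldimethylsilyloxy)pent-1-en-2-yl]alane | C=C(CCCO[Si](C)(C)C(C)(C)C)[Al](CC(C)C)CC(C)C | intermediate
12 | 2-[5-(tert-butyldimethylsilyloxy)pent-1-en-2-yl]-4,4,5,5-tetramethyl-1,3,2-dioxaborolane | C=C(CCCO[Si](C)(C)C(C)(C)C)B1OC(C)(C)C(C)(C)O1 | intermediate
13 | diene hydroxy amide (8 with Br replaced by the 5-silyloxypent-1-en-2-yl group) | CN(C)C(=O)C[C@H]1[C@@H](O)C(C(=C)CCCO[Si](C)(C)C(C)(C)C)=C(C)C[C@H]1O[Si](C)(C)C(C)(C)C | intermediate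
14 | (4S)-dihydro hydroxy amide | CN(C)C(=O)C[C@H]1[C@@H](O)C([C@@H](C)CCCO[Si](C)(C)C(C)(C)C)=C(C)C[C@H]1O[Si](C)(C)C(C)(C)C | intermediate
15 | C11 dimethylaminomethyl amide (Mannich base, C11 epimers) | CN(C)CC(C(=O)N(C)C)[C@H]1[C@@H](O)C([C@@H](C)CCCO[Si](C)(C)C(C)(C)C)=C(C)C[C@H]1O[Si](C)(C)C(C)(C)C | intermediate
16 | trimethylammonium iodide of 15 | C[N+](C)(C)CC(C(=O)N(C)C)[C@H]1[C@@H](O)C([C@@H](C)CCCO[Si](C)(C)C(C)(C)C)=C(C)C[C@H]1O[Si](C)(C)C(C)(C)C.[I-] | intermediate
17 | α-methylene hydroxy amide | C=C(C(=O)N(C)C)[C@H]1[C@@H](O)C([C@@H](C)CCCO[Si](C)(C)C(C)(C)C)=C(C)C[C@H]1O[Si](C)(C)C(C)(C)C | intermediate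
18 | (R)-2-methylbutanoic acid | CC[C@@H](C)C(=O)O | starting material
19 | O6-[(2R)-2-methylbutanoyl] ester of 17 | C=C(C(=O)N(C)C)[C@H]1[C@@H](OC(=O)[C@H](C)CC)C([C@@H](C)CCCO[Si](C)(C)C(C)(C)C)=C(C)C[C@H]1O[Si](C)(C)C(C)(C)C | intermediate
20 | bis-desilylated 19 (O8 and O1 hydroxyls free) | C=C(C(=O)N(C)C)[C@H]1[C@@H](OC(=O)[C@H](C)CC)C([C@@H](C)CCCO)=C(C)C[C@H]1O | intermediate
21 | (3aR,4R,7aR)-5-[(2S)-5-hydroxypentan-2-yl]-6-methyl-3-methylidene-2-oxo-2,3,3a,4,7,7a-hexahydro-1-benzofuran-4-yl (2R)-2-methylbutanoate | C=C1C(=O)O[C@@H]2CC(C)=C([C@@H](C)CCCO)[C@H](OC(=O)[C@H](C)CC)[C@H]12 | target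

**Step count and risks**

Total: 12 steps. Longest linear sequence: 10 steps (steps 1–4 and 7–12 from 1); steps 5–6 make boronate 12.

Steps most likely to fail:

Step 4 (the proposed new method). Proton loss from the allyl cation or capture by stray nucleophiles may outrun the tethered amide, and the hemi-orthoamide may partition toward loss of dimethylamine instead of the C6 alkoxide. The fallback uses known chemistry and runs from 6 back to 8. Silver-assisted hydrolytic ring expansion (AgBF4, CaCO3-buffered aqueous acetone), which is established for gem-dibromobicyclo[3.1.0]hexanes, should give the C6 alcohols without facial control, that is 8 together with its C6 epimer, the trans alcohol F1. Oxidation of the mixture with Dess–Martin periodinane converges on the 5-bromo enone F2. LiBH(sBu)3 in THF at −78 °C should then add hydride to C6 from the face opposite the C7 and C8 substituents and return the all-cis alcohol 8.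

Step 8. Facial selectivity at C4 may be poor if the rotamers about C5–C4 are not biased or if the amide competes as directing group, and the allylic C5=C10 alkene may be over-reduced. The fallback changes from substrate direction to reagent control and runs from 13 back to 14. O6 is masked with N-(trimethylsilyl)imidazole as the trimethylsilyl ether F3. C4=C15 is hydrogenated with a chiral cationic iridium phosphine–oxazoline catalyst, [Ir(cod)((S)-tBu-PHOX)][B(C6H3(CF3)2)4] or its mirror image, whichever proves matched for (4S), to give the saturated silyl ether F4. K2CO3 in MeOH then removes only the trimethylsilyl group and returns 14.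

Step 12. Alcoholysis of the tertiary acrylamide may be slow, and harsher acid would invite ionisation or migration of the allylic O6 ester or amine addition to the methylene lactone. The fallback makes the acyl group reactive before desilylation and runs from 19 to 21. O-ethylation of the amide with Et3OBF4 (2,6-di-tert-butyl-4-methylpyridine, CH2Cl2) gives the imidate salt F5. Hydrolysis at pH 4–5 expels dimethylamine and leaves the ethyl ester F6. HF·pyridine in THF removes both silyl groups to give the dihydroxy ester F7, which should lactonise onto O8 on standing or with pyridinium 4-toluenesulfonate to reach 21.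

Further compounds
F1 | step 4 | C6 epimer of 8 (O6 trans to C11) | CN(C)C(=O)C[C@H]1[C@H](O)C(Br)=C(C)C[C@H]1O[Si](C)(C)C(C)(C)C
F2 | step 4 | 5-bromo enone (C6 ketone of 8) | CN(C)C(=O)C[C@H]1C(=O)C(Br)=C(C)C[C@H]1O[Si](C)(C)C(C)(C)C
F3 | step 8 | O6-trimethylsilyl ether of 13 | CN(C)C(=O)C[C@H]1[C@@H](O[Si](C)(C)C)C(C(=C)CCCO[Si](C)(C)C(C)(C)C)=C(C)C[C@H]1O[Si](C)(C)C(C)(C)C
F4 | step 8 | O6-trimethylsilyl ether of 14 | CN(C)C(=O)C[C@H]1[C@@H](O[Si](C)(C)C)C([C@@H](C)CCCO[Si](C)(C)C(C)(C)C)=C(C)C[C@H]1O[Si](C)(C)C(C)(C)C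
F5 | step 12 | O-ethyl imidate tetrafluoroborate of 19 | CCOC(=[N+](C)C)C(=C)[C@H]1[C@@H](OC(=O)[C@H](C)CC)C([C@@H](C)CCCO[Si](C)(C)C(C)(C)C)=C(C)C[C@H]1O[Si](C)(C)C(C)(C)C.F[B-](F)(F)F
F6 | step 12 | ethyl ester analogue of 19 | CCOC(=O)C(=C)[C@H]1[C@@H](OC(=O)[C@H](C)CC)C([C@@H](C)CCCO[Si](C)(C)C(C)(C)C)=C(C)C[C@H]1O[Si](C)(C)C(C)(C)C
F7 | step 12 | bis-desilylated F6 | CCOC(=O)C(=C)[C@H]1[C@@H](OC(=O)[C@H](C)CC)C([C@@H](C)CCCO)=C(C)C[C@H]1O
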